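**Plan**
1. Retrosynthesis: O1–C2 and C3–C4 of the lower pyran ring (ring C) are cut together, back to a salicylaldehyde on ring A and an α-hydroxy ketone carrying ring B; the interflavan C4–C8 bond is cut to a flavanone and a metalated phloroglucinol ether; the upper C2–aryl bond is cut to a chromone and an arylboronic acid.
2. Enabling feature: in the lower unit O1 (on C8a) and C4 (on C4a) are ortho on phloroglucinol ring A, C2 carries ring B and C3 an oxygen, so ring C can be closed in one operation as a flat, aromatic 3-hydroxybenzopyrylium (flavylium) ring without any stereocentre; the extra unsaturation is the helper and is removed in steps 10 and 11.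
3. Forward order: upper flavanone, aryl addition at C4 and ionic hydrogenation (2,4-cis flavan), free O1 and ortho-formyl group on ring A, flavylium ring C (key step), flavan-3-one, cis-flavan-3-ol, global debenzylation.
4. Stereochemistry: upper C2 (S) from a chiral rhodium catalyst; upper C4 (S) from pseudoaxial hydride delivery to the C4 cation; lower C2 and C3 (R,R) together from a dynamic kinetic resolution that funnels the C2-labile flavan-3-one into the 2,3-cis alcohol.
5. All phenols travel as benzyl ethers; only O1 of the lower unit is freed (through a methoxymethyl ether), so it alone can enter the ring closure and the 4→8 linkage is fixed.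

Key step: step 9

Remark: the target is read as 2,4-cis in the upper unit and 2,3-cis in the lower unit.

**Step 1**
Reactants: 1 7-hydroxy-4H-chromen-4-one
Product: 2 7-(benzyloxy)-4H-chromen-4-one
Conditions: BnBr, K2CO3, DMF, 25 °C
Reagents that add atoms: benzyl bromide (BrCc1ccccc1)
Why: Williamson ether synthesis on the acidic phenol gives a benzyl ether that survives all later steps and falls in the final hydrogenolysis.

**Step 2**
Reactants: 2 7-(benzyloxy)-4H-chromen-4-one, 3 [4-(benzyloxy)phenyl]boronic acid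
Product: 4 (2S)-7-(benzyloxy)-2-[4-(benzyloxy)phenyl]-2,3-dihydro-4H-chromen-4-one
Conditions: [Rh(OH)(cod)]2 (1.5 mol%), (S)-MeO-F12-BIPHEP (3.3 mol%), toluene/H2O, 25 °C
Reagents that add atoms: none
Why: Hayashi–Miyaura asymmetric 1,4-addition to the chromone, in which the (S)-ligand (the enantiomer that gives (S)-3-arylcyclohexanones from cyclohex-2-enone) should place the aryl group on the face of C2 that gives the 2S ketone, under neutral conditions that avoid retro-oxa-Michael ring opening.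

**Step 3**
Reactants: 5 3,5-bis(benzyloxy)phenol
Product: 6 1,3-bis(benzyloxy)-5-(methoxymethoxy)benzene
Conditions: NaH, DMF, 0 °C; MOMCl, 0 → 25 °C
Reagents that add atoms: chloromethyl methyl ether (COCCl)
Why: O-alkylation of the sodium phenoxide (Williamson type) marks the oxygen that becomes O1 of the lower unit with the strongest ortho-directing group of the ring.

**Step 4**
Reactants: 6 1,3-bis(benzyloxy)-5-(methoxymethoxy)benzene, 4 (2S)-7-(benzyloxy)-2-[4-(benzyloxy)phenyl]-2,3-dihydro-4H-chromen-4-one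
Product: 9 (2S)-7-(benzyloxy)-2-[4-(benzyloxy)phenyl]-4-[2,4-bis(benzyloxy)-6-(methoxymethoxy)phenyl]chroman-4-ol (both C4 epimers), via aryllithium 7 (not isolated), via arylcerium dichloride 8 (not isolated)
Conditions: n-BuLi, THF, 0 °C; CeCl3, THF, −78 °C; then 4, −78 → −40 °C; aq. NH4Cl
Reagents that add atoms: none
Why: Directed ortho-metalation between the methoxymethoxy and a benzyloxy group, then organocerium 1,2-addition, whose low basicity should spare the enolisable flavanone from C3 deprotonation and C2 epimerisation; the carbinol centre C4 forms unselectively and is erased in step 5.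

**Step 5**
Reactants: 9 (2S)-7-(benzyloxy)-2-[4-(benzyloxy)phenyl]-4-[2,4-bis(benzyloxy)-6-(methoxymethoxy)phenyl]chroman-4-ol
Product: 10 (2S,4S)-7-(benzyloxy)-2-[4-(benzyloxy)phenyl]-4-[2,4-bis(benzyloxy)-6-(methoxymethoxy)phenyl]chromane
Conditions: Et3SiH, CF3CO2H, CH2Cl2, −78 → −40 °C
Reagents that add atoms: none
Why: Ionic hydrogenation, in which hydride should enter the doubly benzylic C4 cation along the pseudoaxial trajectory on the face syn to H2 of the half-chair with the C2 aryl group equatorial, so the bulky 4-aryl group ends equatorial and the 2,4-cis (4S) configuration, also the more stable one, results.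

**Step 6**
Reactants: 10 (2S,4S)-7-(benzyloxy)-2-[4-(benzyloxy)phenyl]-4-[2,4-bis(benzyloxy)-6-(methoxymethoxy)phenyl]chromane
Product: 11 3,5-bis(benzyloxy)-2-[(2S,4S)-7-(benzyloxy)-2-[4-(benzyloxy)phenyl]chroman-4-yl]phenol
Conditions: ZnBr2, n-PrSH, CH2Cl2, 0 °C
Reagents that add atoms: none
Why: Lewis acid mediated acetal cleavage, in which the thiol traps the methoxymethyl cation before it can alkylate the electron-rich ring, while benzyl ethers and the interflavan bond stay intact.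

**Step 7**
Reactants: 11 3,5-bis(benzyloxy)-2-[(2S,4S)-7-(benzyloxy)-2-[4-(benzyloxy)phenyl]chroman-4-yl]phenol
Product: 12 4,6-bis(benzyloxy)-3-[(2S,4S)-7-(benzyloxy)-2-[4-(benzyloxy)phenyl]chroman-4-yl]-2-hydroxybenzaldehyde
Conditions: MgCl2, Et3N, (CH2O)n, MeCN, 80 °C
Reagents that add atoms: paraformaldehyde (C=O)
Why: Casnati–Skattebøl ortho-formylation, in which the magnesium phenoxide delivers formaldehyde only to the single free ortho carbon (the later C4a) and hydride transfer to a second formaldehyde gives the aldehyde.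

**Step 8**
Reactants: 13 1-[4-(benzyloxy)phenyl]-2-bromoethan-1-one
Product: 15 1-[4-(benzyloxy)phenyl]-2-hydroxyethan-1-one, via phenacyl formate 14 (not isolated)
Conditions: HCO2Na, EtOH/H2O, reflux
Reagents that add atoms: sodium formate ([Na+].[O-]C=O)
Why: SN2 displacement of the α-bromide by formate followed by in situ solvolysis of the formate ester gives the α-hydroxy ketone without strongly basic conditions.

**Step 9**
Reactants: 12 4,6-bis(benzyloxy)-3-[(2S,4S)-7-(benzyloxy)-2-[4-(benzyloxy)phenyl]chroman-4-yl]-2-hydroxybenzaldehyde, 15 1-[4-(benzyloxy)phenyl]-2-hydroxyethan-1-one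
Product: 17 5,7-bis(benzyloxy)-2-[4-(benzyloxy)phenyl]-8-[(2S,4S)-7-(benzyloxy)-2-[4-(benzyloxy)phenyl]chroman-4-yl]-3-hydroxychromenylium chloride, via alpha-hydroxychalcone 16 (not isolated)
Conditions: dry HCl (g), EtOAc, 0 → 25 °C; salt precipitated with Et2O
Reagents that add atoms: hydrogen chloride (Cl)
Why: An acid-catalysed crossed aldol condensation joins the enol carbon of 15 (C3, already carrying its oxygen) to the formyl carbon C4 of 12 and gives enone 16. The free phenol O1 on C8a then adds to the aryl ketone carbon C2 (6-exo-trig hemiketalisation after E/Z equilibration of the enone), and loss of water aromatises ring C to the benzopyrylium. The closest known reaction type is the classical flavylium (anthocyanidin) synthesis from a 2-hydroxybenzaldehyde and an ω-oxygenated acetophenone. No stereocentre is created: C2, C3 and C4 are sp2 in 17 by design, so that C2 and C3 can be set later under catalyst control. The step needs O1 to react in preference to O5 and O7, and cross-condensation in preference to self-condensation. The first is secured because O1 is the only free hydroxyl of ring A and sits ortho to the formyl group; the second because 12 cannot enolise and 15 enolises only toward C3, while the formyl group deactivates ring A against acid cleavage of the C4–C8 interflavan bond.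

**Step 10**
Reactants: 17 5,7-bis(benzyloxy)-2-[4-(benzyloxy)phenyl]-8-[(2S,4S)-7-(benzyloxy)-2-[4-(benzyloxy)phenyl]chroman-4-yl]-3-hydroxychromenylium chloride
Product: 19 5,7-bis(benzyloxy)-2-[4-(benzyloxy)phenyl]-8-[(2S,4S)-7-(benzyloxy)-2-[4-(benzyloxy)phenyl]chroman-4-yl]chroman-3-one (both C2 epimers), via 4H-chromen-3-ol 18 (not isolated)
Conditions: Hantzsch ester (diethyl 2,6-dimethyl-1,4-dihydropyridine-3,5-dicarboxylate), CH2Cl2, 0 → 25 °C, argon
Reagents that add atoms: none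
Why: Hydride transfer from the dihydropyridine to C4 of the benzopyrylium ion (transfer hydrogenation of a flavylium salt) gives the enol, which tautomerises to the flavan-3-one; attack at C2 would give the other enol of the same ketone, and the mild donor should leave the carbonyl group untouched.

**Step 11**
Reactants: 19 5,7-bis(benzyloxy)-2-[4-(benzyloxy)phenyl]-8-[(2S,4S)-7-(benzyloxy)-2-[4-(benzyloxy)phenyl]chroman-4-yl]chroman-3-one
Product: 20 (2R,3R)-5,7-bis(benzyloxy)-2-[4-(benzyloxy)phenyl]-8-[(2S,4S)-7-(benzyloxy)-2-[4-(benzyloxy)phenyl]chroman-4-yl]chroman-3-ol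
Conditions: RuCl2[(S)-binap][(R,R)-dpen] (2 mol%), KOt-Bu (20 mol%), H2 (10 atm), i-PrOH/toluene, 25 °C
Reagents that add atoms: none
Why: Noyori asymmetric hydrogenation with dynamic kinetic resolution: the base should epimerise C2 (α to the ketone, benzylic and O-substituted) faster than reduction, and the catalyst (the enantiomer that turns racemic 2-alkylcyclohexanones into cis-(1R,2R)-alcohols) should reduce only the 2R ketone from the face anti to the C2 aryl group, setting C2 and C3 as the 2,3-cis (2R,3R) pair.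

**Step 12**
Reactants: 20 (2R,3R)-5,7-bis(benzyloxy)-2-[4-(benzyloxy)phenyl]-8-[(2S,4S)-7-(benzyloxy)-2-[4-(benzyloxy)phenyl]chroman-4-yl]chroman-3-ol
Product: 21 (2R,3R)-8-[(2S,4S)-7-hydroxy-2-(4-hydroxyphenyl)chroman-4-yl]-2-(4-hydroxyphenyl)chromane-3,5,7-triol
Conditions: H2 (1 atm), Pd(OH)2/C, THF/MeOH, 25 °C
Reagents that add atoms: none
Why: Hydrogenolysis of the five benzyl ethers under neutral conditions should leave the benzylic C2–O bonds of both pyran rings and the interflavan bond intact.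

**Compound list**
1 | 7-hydroxy-4H-chromen-4-one | O=c1ccoc2cc(O)ccc12 | starting material
2 | 7-(benzyloxy)-4H-chromen-4-one | O=c1ccoc2cc(OCc3ccccc3)ccc12 | intermediate
3 | [4-(benzyloxy)phenyl]boronic acid | OB(O)c1ccc(OCc2ccccc2)cc1 | starting material
4 | (2S)-7-(benzyloxy)-2-[4-(benzyloxy)phenyl]-2,3-dihydro-4H-chromen-4-one | O=C1C[C@@H](c2ccc(OCc3ccccc3)cc2)Oc2cc(OCc3ccccc3)ccc12 | intermediate
5 | 3,5-bis(benzyloxy)phenol | Oc1cc(OCc2ccccc2)cc(OCc2ccccc2)c1 | starting material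
6 | 1,3-bis(benzyloxy)-5-(methoxymethoxy)benzene | COCOc1cc(OCc2ccccc2)cc(OCc2ccccc2)c1 | intermediate
7 | [2,4-bis(benzyloxy)-6-(methoxymethoxy)phenyl]lithium | [Li]c1c(OCOC)cc(OCc2ccccc2)cc1OCc1ccccc1 | intermediate
8 | [2,4-bis(benzyloxy)-6-(methoxymethoxy)phenyl]cerium dichloride | Cl[Ce](Cl)c1c(OCOC)cc(OCc2ccccc2)cc1OCc1ccccc1 | intermediate
9 | (2S)-7-(benzyloxy)-2-[4-(benzyloxy)phenyl]-4-[2,4-bis(benzyloxy)-6-(methoxymethoxy)phenyl]chroman-4-ol (both C4 epimers) | COCOc1cc(OCc2ccccc2)cc(OCc2ccccc2)c1C1(O)C[C@@H](c2ccc(OCc3ccccc3)cc2)Oc2cc(OCc3ccccc3)ccc21 | intermediate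
10 | (2S,4S)-7-(benzyloxy)-2-[4-(benzyloxy)phenyl]-4-[2,4-bis(benzyloxy)-6-(methoxymethoxy)phenyl]chromane | COCOc1cc(OCc2ccccc2)cc(OCc2ccccc2)c1[C@H]1C[C@@H](c2ccc(OCc3ccccc3)cc2)Oc2cc(OCc3ccccc3)ccc21 | intermediate
11 | 3,5-bis(benzyloxy)-2-[(2S,4S)-7-(benzyloxy)-2-[4-(benzyloxy)phenyl]chroman-4-yl]phenol | Oc1cc(OCc2ccccc2)cc(OCc2ccccc2)c1[C@H]1C[C@@H](c2ccc(OCc3ccccc3)cc2)Oc2cc(OCc3ccccc3)ccc21 | intermediate
12 | 4,6-bis(benzyloxy)-3-[(2S,4S)-7-(benzyloxy)-2-[4-(benzyloxy)phenyl]chroman-4-yl]-2-hydroxybenzaldehyde | O=Cc1c(O)c([C@H]2C[C@@H](c3ccc(OCc4ccccc4)cc3)Oc3cc(OCc4ccccc4)ccc32)c(OCc2ccccc2)cc1OCc1ccccc1 | intermediate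
13 | 1-[4-(benzyloxy)phenyl]-2-bromoethan-1-one | O=C(CBr)c1ccc(OCc2ccccc2)cc1 | starting material
14 | 2-[4-(benzyloxy)phenyl]-2-oxoethyl formate | O=COCC(=O)c1ccc(OCc2ccccc2)cc1 | intermediate
15 | 1-[4-(benzyloxy)phenyl]-2-hydroxyethan-1-one | O=C(CO)c1ccc(OCc2ccccc2)cc1 | intermediate
16 | 1-[4-(benzyloxy)phenyl]-3-{4,6-bis(benzyloxy)-3-[(2S,4S)-7-(benzyloxy)-2-[4-(benzyloxy)phenyl]chroman-4-yl]-2-hydroxyphenyl}-2-hydroxyprop-2-en-1-one (alkene geometry not fixed under the acid) | O=C(c1ccc(OCc2ccccc2)cc1)C(O)=Cc1c(O)c([C@H]2C[C@@H](c3ccc(OCc4ccccc4)cc3)Oc3cc(OCc4ccccc4)ccc32)c(OCc2ccccc2)cc1OCc1ccccc1 | intermediate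
17 | 5,7-bis(benzyloxy)-2-[4-(benzyloxy)phenyl]-8-[(2S,4S)-7-(benzyloxy)-2-[4-(benzyloxy)phenyl]chroman-4-yl]-3-hydroxychromenylium chloride | Oc1cc2c(OCc3ccccc3)cc(OCc3ccccc3)c([C@H]3C[C@@H](c4ccc(OCc5ccccc5)cc4)Oc4cc(OCc5ccccc5)ccc43)c2[o+]c1-c1ccc(OCc2ccccc2)cc1.[Cl-] | intermediate
18 | 5,7-bis(benzyloxy)-2-[4-(benzyloxy)phenyl]-8-[(2S,4S)-7-(benzyloxy)-2-[4-(benzyloxy)phenyl]chroman-4-yl]-4H-chromen-3-ol | OC1=C(c2ccc(OCc3ccccc3)cc2)Oc2c(C1)c(OCc1ccccc1)cc(OCc1ccccc1)c2[C@H]1C[C@@H](c2ccc(OCc3ccccc3)cc2)Oc2cc(OCc3ccccc3)ccc21 | intermediate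
19 | 5,7-bis(benzyloxy)-2-[4-(benzyloxy)phenyl]-8-[(2S,4S)-7-(benzyloxy)-2-[4-(benzyloxy)phenyl]chroman-4-yl]chroman-3-one (both C2 epimers, C2 labile) | O=C1Cc2c(OCc3ccccc3)cc(OCc3ccccc3)c([C@H]3C[C@@H](c4ccc(OCc5ccccc5)cc4)Oc4cc(OCc5ccccc5)ccc43)c2OC1c1ccc(OCc2ccccc2)cc1 | intermediate
20 | (2R,3R)-5,7-bis(benzyloxy)-2-[4-(benzyloxy)phenyl]-8-[(2S,4S)-7-(benzyloxy)-2-[4-(benzyloxy)phenyl]chroman-4-yl]chroman-3-ol | c1ccccc1COc1ccc([C@@H]2C[C@H](c3c(OCc5ccccc5)cc(OCc5ccccc5)c4c3O[C@H](c3ccc(OCc5ccccc5)cc3)[C@H](O)C4)c3ccc(OCc5ccccc5)cc3O2)cc1 | intermediate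
21 | (2R,3R)-8-[(2S,4S)-7-hydroxy-2-(4-hydroxyphenyl)chroman-4-yl]-2-(4-hydroxyphenyl)chromane-3,5,7-triol (CNP0254623.1) | Oc1ccc([C@@H]2C[C@H](c3c(O)cc(O)c4c3O[C@H](c3ccc(O)cc3)[C@H](O)C4)c3ccc(O)cc3O2)cc1 | target

**Step count and risks**
Total steps: 12. Longest linear sequence: 10 steps (steps 1, 2, 4, 5, 6, 7, 9, 10, 11, 12).

Step 4 (aryl addition to the flavanone). The hindered aryl nucleophile may deprotonate C3 instead of adding, which would open the pyran ring by retro-oxa-Michael reaction and racemise C2, or it may fail to add for steric reasons. The fallback sets out from 4 (with aryllithium 7 from 6) and returns at 10, so it also replaces step 5. Ketone 4 would be converted with Tf2O and 2,6-di-tert-butyl-4-methylpyridine in CH2Cl2, without strong base, into (2S)-7-(benzyloxy)-2-[4-(benzyloxy)phenyl]-2H-chromen-4-yl trifluoromethanesulfonate F1. Aryllithium 7 would be transmetalated with ZnCl2 to chlorido[2,4-bis(benzyloxy)-6-(methoxymethoxy)phenyl]zinc F2. Negishi coupling of F1 and F2 (Pd(OAc)2, SPhos, THF, 50 °C) should give (2S)-7-(benzyloxy)-2-[4-(benzyloxy)phenyl]-4-[2,4-bis(benzyloxy)-6-(methoxymethoxy)phenyl]-2H-chromene F3. Homogeneous hydrogenation with [Ir(cod)(PCy3)(py)]PF6 under H2 in CH2Cl2 should add hydrogen anti to the C2 aryl group and give the 2,4-cis compound 10 without touching the benzyl ethers.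

Step 9 (key step). Prolonged exposure to dry HCl may cleave benzyl ethers or open the upper C2–O bond, and electron-rich rings may attack C4 of the flavylium ion. The fallback sets out from 12 and returns at 19 under near-neutral conditions. An amine-catalysed Petasis-type condensation of 12 with (E)-2-[4-(benzyloxy)phenyl]vinylboronic acid (Bn2NH 20 mol%, dioxane, 90 °C) would form the same two bonds by alkenyl transfer to C4 and oxa-6π electrocyclisation. It should give 5,7-bis(benzyloxy)-2-[4-(benzyloxy)phenyl]-8-[(2S,4S)-7-(benzyloxy)-2-[4-(benzyloxy)phenyl]chroman-4-yl]-2H-chromene F4 as both C2 epimers. Hydroboration and oxidation (BH3·THF, then NaOH/H2O2) should give the 2,3-trans alcohol 5,7-bis(benzyloxy)-2-[4-(benzyloxy)phenyl]-8-[(2S,4S)-7-(benzyloxy)-2-[4-(benzyloxy)phenyl]chroman-4-yl]chroman-3-ol F5 as a mixture of both lower-unit antipodes. Dess–Martin oxidation converges this mixture on ketone 19.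

Step 11 (dynamic kinetic resolution). Epimerisation at C2 may be slower than reduction, or the facial preference of the catalyst may be opposed by the chiral upper unit, so that diastereomer mixtures result. The catalyst enantiomer is chosen by analogy with 2-alkylcyclohexanones and its sense on this α-aryloxy ketone is untested. The fallback sets out from 12 and returns at 20, with reagent-controlled hydroboration in place of the dynamic reduction.
- Reduction of 12 with NaBH4 (THF/MeOH, 0 °C) would give 3,5-bis(benzyloxy)-2-[(2S,4S)-7-(benzyloxy)-2-[4-(benzyloxy)phenyl]chroman-4-yl]-6-(hydroxymethyl)phenol F6.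
- Acid-catalysed generation of the ortho-quinone methide from F6 (camphorsulfonic acid 10 mol%, CH2Cl2, 0 °C) in the presence of excess 1-(benzyloxy)-4-ethynylbenzene should give, by inverse-demand oxa-[4+2] cycloaddition, 5,7-bis(benzyloxy)-2-[4-(benzyloxy)phenyl]-8-[(2S,4S)-7-(benzyloxy)-2-[4-(benzyloxy)phenyl]chroman-4-yl]-4H-chromene F7.
- Asymmetric hydroboration with IpcBH2 derived from (+)-α-pinene (THF, −25 °C; then NaOH/H2O2) should add H to C2 and B to C3 from the same face and give (2R,3S)-5,7-bis(benzyloxy)-2-[4-(benzyloxy)phenyl]-8-[(2S,4S)-7-(benzyloxy)-2-[4-(benzyloxy)phenyl]chroman-4-yl]chroman-3-ol F8. This is the borane enantiomer that gives (1S,2R)-trans-2-arylcycloalkanols from 1-arylcycloalkenes.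
- Dess–Martin oxidation would give (2R)-5,7-bis(benzyloxy)-2-[4-(benzyloxy)phenyl]-8-[(2S,4S)-7-(benzyloxy)-2-[4-(benzyloxy)phenyl]chroman-4-yl]chroman-3-one F9.
- Reduction with LiBH(s-Bu)3 (THF, −78 °C) from the face anti to the C2 aryl group should give 20.

**Further compounds**
F1 | step 4 | (2S)-7-(benzyloxy)-2-[4-(benzyloxy)phenyl]-2H-chromen-4-yl trifluoromethanesulfonate | O=S(=O)(OC1=C[C@@H](c2ccc(OCc3ccccc3)cc2)Oc2cc(OCc3ccccc3)ccc12)C(F)(F)F
F2 | step 4 | chlorido[2,4-bis(benzyloxy)-6-(methoxymethoxy)phenyl]zinc | Cl[Zn]c1c(OCOC)cc(OCc2ccccc2)cc1OCc1ccccc1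
F3 | step 4 | (2S)-7-(benzyloxy)-2-[4-(benzyloxy)phenyl]-4-[2,4-bis(benzyloxy)-6-(methoxymethoxy)phenyl]-2H-chromene | COCOc1cc(OCc2ccccc2)cc(OCc2ccccc2)c1C1=C[C@@H](c2ccc(OCc3ccccc3)cc2)Oc2cc(OCc3ccccc3)ccc21
F4 | step 9 | 5,7-bis(benzyloxy)-2-[4-(benzyloxy)phenyl]-8-[(2S,4S)-7-(benzyloxy)-2-[4-(benzyloxy)phenyl]chroman-4-yl]-2H-chromene (both C2 epimers) | C1=Cc2c(OCc3ccccc3)cc(OCc3ccccc3)c([C@H]3C[C@@H](c4ccc(OCc5ccccc5)cc4)Oc4cc(OCc5ccccc5)ccc43)c2OC1c1ccc(OCc2ccccc2)cc1
F5 | step 9 | 2,3-trans-5,7-bis(benzyloxy)-2-[4-(benzyloxy)phenyl]-8-[(2S,4S)-7-(benzyloxy)-2-[4-(benzyloxy)phenyl]chroman-4-yl]chroman-3-ol (both lower-unit antipodes) | OC1Cc2c(OCc3ccccc3)cc(OCc3ccccc3)c([C@H]3C[C@@H](c4ccc(OCc5ccccc5)cc4)Oc4cc(OCc5ccccc5)ccc43)c2OC1c1ccc(OCc2ccccc2)cc1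
F6 | step 11 | 3,5-bis(benzyloxy)-2-[(2S,4S)-7-(benzyloxy)-2-[4-(benzyloxy)phenyl]chroman-4-yl]-6-(hydroxymethyl)phenol | OCc1c(O)c([C@H]2C[C@@H](c3ccc(OCc4ccccc4)cc3)Oc3cc(OCc4ccccc4)ccc32)c(OCc2ccccc2)cc1OCc1ccccc1
F7 | step 11 | 5,7-bis(benzyloxy)-2-[4-(benzyloxy)phenyl]-8-[(2S,4S)-7-(benzyloxy)-2-[4-(benzyloxy)phenyl]chroman-4-yl]-4H-chromene | C1(c2ccc(OCc3ccccc3)cc2)=CCc2c(OCc3ccccc3)cc(OCc3ccccc3)c([C@H]3C[C@@H](c4ccc(OCc5ccccc5)cc4)Oc4cc(OCc5ccccc5)ccc43)c2O1
F8 | step 11 | (2R,3S)-5,7-bis(benzyloxy)-2-[4-(benzyloxy)phenyl]-8-[(2S,4S)-7-(benzyloxy)-2-[4-(benzyloxy)phenyl]chroman-4-yl]chroman-3-ol | c1ccccc1COc1ccc([C@@H]2C[C@H](c3c(OCc5ccccc5)cc(OCc5ccccc5)c4c3O[C@H](c3ccc(OCc5ccccc5)cc3)[C@@H](O)C4)c3ccc(OCc5ccccc5)cc3O2)cc1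
F9 | step 11 | (2R)-5,7-bis(benzyloxy)-2-[4-(benzyloxy)phenyl]-8-[(2S,4S)-7-(benzyloxy)-2-[4-(benzyloxy)phenyl]chroman-4-yl]chroman-3-one | c1ccccc1COc1ccc([C@@H]2C[C@H](c3c(OCc5ccccc5)cc(OCc5ccccc5)c4c3O[C@H](c3ccc(OCc5ccccc5)cc3)C(=O)C4)c3ccc(OCc5ccccc5)cc3O2)cc1
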